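## Structural features

Mollicellin A is a tetracyclic depsidone with no stereocentre. Ring A and ring B are joined twice, by a diaryl ether (a5–O–b6) and by an aryl ester (a6–C(=O)–O–b1), so that a seven-membered dioxepinone lies between them. Ring B also carries a fused 2,2-dimethylpyran-4-one (b3–O–C(CH3)2–CH2–C(=O)–b4). Both benzene rings are pentasubstituted (only a2 and b2 are C–H), so there are no neighbouring stereocentres to relate, only substituent order to control. The fragile groups are the salicylaldehyde (a3 OH, a4 CHO), the lactone (an aryl ester with a phenoxide leaving group, opened by base and nucleophiles) and the chromanone (retro-oxa-Michael opening under base). The real difficulty is the central ring: the ether links two di-ortho-substituted carbons and the a6 carboxyl sits between the a1 methyl and the a5 oxygen, so both classical closures (aryl ether coupling, esterification of a 2,6-disubstituted benzoic acid) are hindered. The feature used here is that ring A is a resorcinol monoaryl ether with a carbon substituent at a4 between the two oxygens and a carboxyl at a6 para to the a3 hydroxyl. That is the pattern a vinylketene–alkynyl ether benzannulation delivers, and a5 and a6 are the two atoms that can be tied to ring B beforehand through the b6 and b1 oxygens.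

## Logic of the disconnections

28 to 26 and 27. The b4–C(=O) bond and the b3–O–C(CH3)2 bond are cut. Ring B of 26 is an orcinol-type ring in which b4 is the only free position ortho to the free hydroxyl and para to the second oxygen. This removes a ring and five carbons. The forward step must acylate b4 rather than b2 and must spare the aldehyde and the lactone in strong acid.

26 to 25, 24 and 23. Only functional groups change: the b3 O–benzyl bond, the a4 aldehyde (from the alcohol) and the O–Si bond. The a4 carbon is carried as a silyl-protected hydroxymethyl group because neither an aldehyde nor a free alcohol would survive the organolithium and ketene stages, and the b3 oxygen stays benzylated until the last C–C bond is due. The demand is three orthogonal unmasking steps that leave the lactone intact.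

23 to 18. The bonds a1–a6, a5–a6, a3–a4 and a2–a3 are cut (and a3–a6 is restored), which opens ring A and the seven-membered ring; 18 and 23 differ only by N2. The hindered ester and the ether oxygen already exist in 18 as unhindered open-chain bonds, and ring A shrinks to a four-carbon diazo ketoester arm and an alkyne. The forward step must give vinyl migration in the Wolff step, intramolecular ketene–alkyne union through the catechol tether, and electrocyclic ring opening and closure.

18 to 17, then 15 and 16. The a3–a6 carbon–carbon bond is cut. A diazoacetate adds to an aldehyde under mild base and the carbinol is then oxidised, so no heat or acid meets the alkynyl ether. The demand is an oxidation that does not release acid onto the alkynyl ether.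

15 to 12 and 13. The b1 O–acyl bond is cut. The ester can only be made after the organolithium step, and a free phenol next to the alkynyl ether is judged liable to add across it, so the b1 oxygen is stored as a silyl ether and released by fluoride directly as the phenoxide. The demand is cleavage of the aryl silyl ether in the presence of the alkyl silyl ether.

12 to 9 and 10. The alkyne C–CH2 bond is cut and the triple bond is traced to a dichlorovinyl ether. The a4 carbon arrives with its protected oxygen in a single operation. The demand is that the b1 protecting group resists n-BuLi.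

9 to 7, then 5 and 6. The b6 O–vinyl bond is cut and the b1 protecting group is changed. During the base-mediated vinyl ether formation the b1 oxygen must carry an alkyl group, because a silyl group would migrate between the two adjacent oxygens. Afterwards the allyl group is exchanged for the fluoride-labile silyl group. The demand is addition of a 2,6-disubstituted phenoxide.

5 to 3, 2 and 1. The b3 O–benzyl bond, the b6 C–O bond and the b1 O–allyl bond are cut. The two oxygens of 1 become b1 and b3, and the third enters para to the free hydroxyl of 2, which fixes the allyl group on b1. Reduction gives a hydroquinone whose two hydroxyls differ in hindrance and acidity. The demands are a statistical monoallylation and a selective monobenzylation.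

## Other disconnections considered

Alternative 1: The cut runs through the ester C–O(b1) bond and the a6–a1 bond, so ring A becomes an open tetraketide chain attached to ring B.
- Forward step: the diketo-dioxinone A1 is heated with the bromophenol A2 (complete ring B with its chromanone, free b1 hydroxyl, bromine at b6). A1 loses its ketal ketone by retro-hetero-Diels–Alder reaction, the acylketene is captured by the b1 hydroxyl, and base in the same flask drives a6–a1 aldol closure and dehydration to the aryl orsellinate A3.
- In favour: every elementary step is established resorcylate chemistry and no light or diazo compound is needed. The hindered ester is made before ring A exists, which makes it the equal of the chosen plan on that point. The chromanone is already in place, so the late acid-mediated annulation is avoided, and here it is the better plan.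
- Against: A3 has neither the a5–O–b6 ether nor the a4 formyl group. The ether would need an intramolecular copper-mediated coupling between a hydrogen-bonded hydroxyl and a bromide flanked by methyl and acyloxy, under hot basic conditions that an aryl ester tolerates poorly. The formyl group would have to enter at a4 in competition with a2 and b2, and A2 itself needs bromination at b6 rather than b2.
- Comparison: its key step is mechanistically the safer one and the way to A3 is probably shorter. It builds one ring and two bonds where the chosen step builds two rings and four bonds, and it leaves the two hardest problems (hindered ether, a4 carbon) for later steps.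

Alternative 2: Ring B is cut at b6–b5 and b2–b3, and the diaryl ether is traced back to an alkyl aryl ether made by alkylating the a5 hydroxyl of an orsellinic acid with a haloacetone, which gives the aryloxyacetone A4.
- Forward step: A4 is treated with methyl (E)-but-2-enoate A5 and a tert-butoxide base. Michael addition through the aryloxy-bearing carbon and Claisen closure by the methyl ketone enolate should give the trans dione A6 (racemic; both stereocentres vanish on aromatisation).
- In favour: the ether oxygen is attached by simple alkylation, so no coupling at a di-ortho-substituted aryl carbon is needed; the chosen plan also avoids this, so the two are equal here. The reagents are cheap, and the enolate chemistry is better founded than the chosen cascade.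
- Against: the carboxyl and phenol of A4 consume base and may need protection, and the first enolate must form on the aryloxy side. After A6 the route still needs dehydrogenation to the resorcinol ring, lactonisation, chromanone annulation and formylation at a4.
- Comparison: it lowers the oxidation level of ring B only to raise it again and creates two stereocentres merely to erase them. It needs at least four further skeletal operations after its key step against one for the chosen route, and a4 regiocontrol stays unsolved.

Alternative 3: The lactone carbon is removed by cutting a6–C(=O) and C(=O)–O(b1), and it is supplied as carbon monoxide A9.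
- Forward step: the iodo diaryl ether A7 (a6 iodide, free b1 hydroxyl, a3 methyl ether, aldehyde and chromanone in place) would add oxidatively to zerovalent palladium formed from Pd(OAc)2 and a wide-bite-angle bisphosphine. A9 inserts and the b1 hydroxyl captures the acylpalladium to give the methyl ether A8, one demethylation from the target.
- In favour: it is the most convergent plan. The sensitive lactone is formed last and never meets earlier reagents, which is better than the chosen plan. The elementary steps are individually well known, so it is better founded, and the final demethylation ortho to the aldehyde can be chelation-controlled.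
- Against: the hard part is only displaced. A7 is the fully substituted diaryl ether, whose making needs a hindered coupling or substitution and an iodination directed to a6. Oxidative addition at an iodide flanked by methyl and aryloxy, and reductive elimination to a seven-membered aryl ester, are both slow cases.
- Comparison: its key step forms one ring and two bonds and needs both arenes complete. The longest linear sequence may be shorter, but the total count is not clearly lower. The chosen plan never forms a bond at a hindered aryl carbon, at the price of an unprecedented cascade.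

Key step: step 10

Remark: the target has no stereocentre, so no step needs stereocontrol; (chloromethoxy)triisopropylsilane (10) and 2,5-dioxopyrrolidin-1-yl 2-diazoacetate (13) are treated as catalogue reagents.

## Steps

Step 1
Reactants: 1 orcinol (5-methylbenzene-1,3-diol)
Product: 2 3-(allyloxy)-5-methylphenol
Conditions: allyl bromide (0.4 equiv), K2CO3, acetone, reflux; excess 1 recovered
Reagents that add atoms: allyl bromide, C=CCBr
Why: Williamson ether synthesis; with the symmetrical diol in excess the monoether should dominate and is separated from the diether and recovered 1.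

Step 2
Reactants: 2 3-(allyloxy)-5-methylphenol
Product: 3 2-(allyloxy)-6-methyl-1,4-benzoquinone
Conditions: K2[ON(SO3)2] (2.2 equiv), KH2PO4 buffer, H2O/acetone, 0 °C to rt
Reagents that add atoms: potassium nitrosodisulfonate (Fremy's salt), [K+].[K+].[O-]S(=O)(=O)N([O])S(=O)(=O)[O-]
Why: Teuber oxidation: a phenol with a free para position is taken to the para-quinone, so the new oxygen (the future b6 oxygen) enters between the allyloxy and methyl groups, as it does for the corresponding methyl ether; the allyl ether is inert to the aminoxyl radical.

Step 3
Reactants: 3 2-(allyloxy)-6-methyl-1,4-benzoquinone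
Product: 5 2-(allyloxy)-4-(benzyloxy)-6-methylphenol, via hydroquinone 4 (not isolated)
Conditions: Na2S2O4, EtOAc/H2O, rt; organic layer dried and concentrated under Ar; BnBr (1.0 equiv), K2CO3, acetone, 50 °C
Reagents that add atoms: benzyl bromide, BrCc1ccccc1
Why: Dithionite reduction of the quinone followed by Williamson benzylation; the 4-hydroxyl (b3) is unhindered and the more acidic, whereas the 1-hydroxyl (b6) is flanked by methyl and allyloxy, so one equivalent of halide should go to b3.

Step 4
Reactants: 5 2-(allyloxy)-4-(benzyloxy)-6-methylphenol; 6 trichloroethylene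
Product: 7 1-(allyloxy)-5-(benzyloxy)-2-[(E)-1,2-dichloroethenyloxy]-3-methylbenzene
Conditions: K2CO3, DMF, 65 °C, Ar
Reagents that add atoms: none
Why: Base turns 6 into dichloroacetylene in the flask and the b6 phenoxide adds to it with anti protonation, the standard entry to (E)-1,2-dichlorovinyl ethers; the electrophile is small enough for a 2,6-disubstituted phenoxide, and the allyl group on the neighbouring oxygen cannot migrate under base.

Step 5
Reactants: 7 1-(allyloxy)-5-(benzyloxy)-2-[(E)-1,2-dichloroethenyloxy]-3-methylbenzene
Product: 9 {5-(benzyloxy)-2-[(E)-1,2-dichloroethenyloxy]-3-methylphenoxy}triisopropylsilane, via phenol 8 (not isolated)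
Conditions: Pd(PPh3)4 (3 mol%), Et2NH, THF, rt; evaporate; iPr3SiCl, imidazole, DMF, rt
Reagents that add atoms: chlorotriisopropylsilane, CC(C)[Si](Cl)(C(C)C)C(C)C
Why: Tsuji–Trost deallylation (zerovalent palladium, amine as allyl acceptor) followed by silylation of the freed b1 phenol; the exchange is made only now because no phenoxide sits next to the silyl ether from here on, and the silyl ether can later be cleaved by fluoride straight to a phenoxide.

Step 6
Reactants: 9 {5-(benzyloxy)-2-[(E)-1,2-dichloroethenyloxy]-3-methylphenoxy}triisopropylsilane; 10 (chloromethoxy)triisopropylsilane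
Product: 12 4-(benzyloxy)-2-methyl-6-[(triisopropylsilyl)oxy]phenyl 3-[(triisopropylsilyl)oxy]prop-1-ynyl ether, via lithium alkynide 11 (not isolated)
Conditions: n-BuLi (2.3 equiv), THF, −78 to −40 °C; 10, −78 to 0 °C
Reagents that add atoms: none
Why: Greene-type alkynyl ether synthesis: n-BuLi eliminates HCl from the dichlorovinyl ether and exchanges the remaining chlorine to give 11, which is alkylated at carbon by the α-chloro ether 10 (SN2 alkylation of an acetylide), so the future a4 carbon arrives already as its silyl ether.

Step 7
Reactants: 12 4-(benzyloxy)-2-methyl-6-[(triisopropylsilyl)oxy]phenyl 3-[(triisopropylsilyl)oxy]prop-1-ynyl ether; 13 2,5-dioxopyrrolidin-1-yl 2-diazoacetate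
Product: 15 5-(benzyloxy)-3-methyl-2-{3-[(triisopropylsilyl)oxy]prop-1-ynyloxy}phenyl 2-diazoacetate, via phenoxide 14 (not isolated)
Conditions: Bu4NF (1.05 equiv) added to 12 and 13, THF, −20 °C
Reagents that add atoms: none
Why: Fluoride cleaves an aryl silyl ether far faster than a primary alkyl silyl ether, and the phenoxide 14 is acylated at once by the active ester 13 (acyl transfer); because the b1 oxygen is never present as the neutral phenol it should not add across the neighbouring alkynyl ether.

Step 8
Reactants: 15 5-(benzyloxy)-3-methyl-2-{3-[(triisopropylsilyl)oxy]prop-1-ynyloxy}phenyl 2-diazoacetate; 16 methacrolein (2-methylprop-2-enal)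
Product: 17 5-(benzyloxy)-3-methyl-2-{3-[(triisopropylsilyl)oxy]prop-1-ynyloxy}phenyl 2-diazo-3-hydroxy-4-methylpent-4-enoate (racemic)
Conditions: DBU (0.2 equiv), MeCN, 0 °C to rt
Reagents that add atoms: none
Why: Base-catalysed aldol-type 1,2-addition of the diazoacetate carbon to the aldehyde; the carbinol centre forms as a racemate and is removed in step 9.

Step 9
Reactants: 17 the 2-diazo-3-hydroxy ester
Product: 18 5-(benzyloxy)-3-methyl-2-{3-[(triisopropylsilyl)oxy]prop-1-ynyloxy}phenyl 2-diazo-4-methyl-3-oxopent-4-enoate
Conditions: Dess–Martin periodinane (1.3 equiv), NaHCO3, CH2Cl2, 0 °C to rt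
Reagents that add atoms: none
Why: Dess–Martin oxidation of the allylic carbinol next to the diazo carbon, a standard route from such aldol adducts to 2-diazo-1,3-ketoesters; the hydrogencarbonate takes up the acetic acid that could otherwise add to the alkynyl ether.

Step 10
Reactants: 18 the diazo ketoester
Product: 23 8-(benzyloxy)-3-hydroxy-1,6-dimethyl-4-{[(triisopropylsilyl)oxy]methyl}-11H-dibenzo[b,e][1,4]dioxepin-11-one, via vinylketene 19 (not isolated), via cyclobutenone 20 (not isolated), via dienylketene 21 (not isolated), via cyclohexadienone 22 (not isolated)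
Conditions: hν (365 nm LED), degassed toluene, 0.003 M, 25 °C; then 90 °C in the dark
Reagents that add atoms: none
Why: Proposed new method: irradiation of 18 expels N2 and the isopropenyl group shifts from the ketone carbon to the carbene carbon (forming a1–a6), the normal photochemical Wolff course of a 2-diazo-1,3-ketoester in which carbon migrates in preference to the ester oxygen substituent, to give 19. The closest known reaction type is the intermolecular benzannulation of photochemically generated vinylketenes with alkoxyalkynes; tying the two partners together through the b1 and b6 oxygens has no precedent. The electrophilic ketene carbon of 19 is attacked by the alkyne carbon remote from oxygen (a3–a4) and the resulting enolate carbon closes onto the oxygen-bearing carbon (a5–a6), so the seven-membered ring closes in the [2+2] event, exo with respect to the alkyne, to give 20; both the polarity of the alkynyl ether and the five-atom catechol tether dictate this orientation. Warming opens the strained 4-vinylcyclobutenone 20 by four-electron conrotatory ring opening to 21, in which the a5=a6 double bond lies inside the seven-membered ring and therefore holds the isopropenyl group cis to the ketene arm. Ring A then closes by thermal six-electron disrotatory electrocyclisation (a2–a3) to 22, which tautomerises irreversibly to the phenol 23. No stereocentre is formed; the quaternary carbon of 20 is transient. The step needs intramolecular capture of the ketene to outrun dimerisation and capture by the phenol of 23 already formed, which high dilution and the short rigid tether should secure, and it needs the ester to reach the E geometry of a lactone, which the 90 °C stage assists.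

Step 11
Reactants: 23 the silyl-protected depsidone
Product: 24 8-(benzyloxy)-3-hydroxy-4-(hydroxymethyl)-1,6-dimethyl-11H-dibenzo[b,e][1,4]dioxepin-11-one
Conditions: HF·pyridine, THF/pyridine, 0 °C to rt
Reagents that add atoms: none
Why: Fluoride cleavage of the primary silyl ether under slightly acidic conditions, chosen over basic fluoride so that the aryl ester lactone is not opened.

Step 12
Reactants: 24 the hydroxymethyl depsidone
Product: 25 8-(benzyloxy)-3-hydroxy-1,6-dimethyl-11-oxo-11H-dibenzo[b,e][1,4]dioxepine-4-carbaldehyde
Conditions: activated MnO2 (excess), CH2Cl2, rt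
Reagents that add atoms: none
Why: MnO2 oxidises benzylic alcohols selectively, and the ortho-hydroxybenzyl alcohol should give the hydrogen-bonded salicylaldehyde without over-oxidation; the b3 oxygen is still benzylated, so ring B is not an oxidisable free phenol.

Step 13
Reactants: 25 the benzyl-protected aldehyde
Product: 26 3,8-dihydroxy-1,6-dimethyl-11-oxo-11H-dibenzo[b,e][1,4]dioxepine-4-carbaldehyde
Conditions: BCl3 (3 equiv), C6HMe5 (3 equiv), CH2Cl2, −78 °C
Reagents that add atoms: none
Why: Lewis acid cleavage of the aryl benzyl ether; pentamethylbenzene traps the benzyl cation before it can alkylate ring B, and at −78 °C the lactone, the diaryl ether and the chelated salicylaldehyde should be left untouched.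

Step 14
Reactants: 26 the b3 phenol; 27 3-methylbut-2-enoic acid
Product: 28 mollicellin A
Conditions: P2O5/MeSO3H (1:10 w/w), 60 °C
Reagents that add atoms: none
Why: Friedel–Crafts acylation by the activated form of 27 followed by oxa-Michael addition of the b3 hydroxyl, the usual one-pot 2,2-dimethylchroman-4-one annulation of phenols; ring B of 26 is an orcinol-type ring, so acylation is expected at b4 (ortho to the free hydroxyl, para to the b1 oxygen) and not at b2 between the two oxygens, while ring A is deactivated by its aldehyde and ester.

## Compound list

1 | orcinol (5-methylbenzene-1,3-diol) | Cc1cc(O)cc(O)c1 | starting material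
2 | 3-(allyloxy)-5-methylphenol | Cc1cc(O)cc(OCC=C)c1 | intermediate
3 | 2-(allyloxy)-6-methyl-1,4-benzoquinone | CC1=CC(=O)C=C(OCC=C)C1=O | intermediate
4 | 2-(allyloxy)-6-methylbenzene-1,4-diol | Cc1cc(O)cc(OCC=C)c1O | intermediate (not isolated)
5 | 2-(allyloxy)-4-(benzyloxy)-6-methylphenol | Cc1cc(OCc2ccccc2)cc(OCC=C)c1O | intermediate
6 | trichloroethylene | ClC=C(Cl)Cl | starting material
7 | 1-(allyloxy)-5-(benzyloxy)-2-[(E)-1,2-dichloroethenyloxy]-3-methylbenzene | Cc1cc(OCc2ccccc2)cc(OCC=C)c1O/C(Cl)=C\Cl | intermediate
8 | 5-(benzyloxy)-2-[(E)-1,2-dichloroethenyloxy]-3-methylphenol | Cc1cc(OCc2ccccc2)cc(O)c1O/C(Cl)=C\Cl | intermediate (not isolated)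
9 | {5-(benzyloxy)-2-[(E)-1,2-dichloroethenyloxy]-3-methylphenoxy}triisopropylsilane | Cc1cc(OCc2ccccc2)cc(O[Si](C(C)C)(C(C)C)C(C)C)c1O/C(Cl)=C\Cl | intermediate
10 | (chloromethoxy)triisopropylsilane | ClCO[Si](C(C)C)(C(C)C)C(C)C | starting material
11 | lithium {4-(benzyloxy)-2-methyl-6-[(triisopropylsilyl)oxy]phenoxy}ethynide | [Li]C#COc1c(C)cc(OCc2ccccc2)cc1O[Si](C(C)C)(C(C)C)C(C)C | intermediate (not isolated)
12 | 4-(benzyloxy)-2-methyl-6-[(triisopropylsilyl)oxy]phenyl 3-[(triisopropylsilyl)oxy]prop-1-ynyl ether | Cc1cc(OCc2ccccc2)cc(O[Si](C(C)C)(C(C)C)C(C)C)c1OC#CCO[Si](C(C)C)(C(C)C)C(C)C | intermediate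
13 | 2,5-dioxopyrrolidin-1-yl 2-diazoacetate | [N-]=[N+]=CC(=O)ON1C(=O)CCC1=O | starting material
14 | tetrabutylammonium 5-(benzyloxy)-3-methyl-2-{3-[(triisopropylsilyl)oxy]prop-1-ynyloxy}phenoxide | CCCC[N+](CCCC)(CCCC)CCCC.Cc1cc(OCc2ccccc2)cc([O-])c1OC#CCO[Si](C(C)C)(C(C)C)C(C)C | intermediate (not isolated)
15 | 5-(benzyloxy)-3-methyl-2-{3-[(triisopropylsilyl)oxy]prop-1-ynyloxy}phenyl 2-diazoacetate | Cc1cc(OCc2ccccc2)cc(OC(=O)C=[N+]=[N-])c1OC#CCO[Si](C(C)C)(C(C)C)C(C)C | intermediate
16 | methacrolein (2-methylprop-2-enal) | C=C(C)C=O | starting material
17 | aryl 2-diazo-3-hydroxy-4-methylpent-4-enoate (aryl as in 15; racemic) | C=C(C)C(O)C(=[N+]=[N-])C(=O)Oc1cc(OCc2ccccc2)cc(C)c1OC#CCO[Si](C(C)C)(C(C)C)C(C)C | intermediate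
18 | aryl 2-diazo-4-methyl-3-oxopent-4-enoate (aryl as in 15; the diazo ketoester) | C=C(C)C(=O)C(=[N+]=[N-])C(=O)Oc1cc(OCc2ccccc2)cc(C)c1OC#CCO[Si](C(C)C)(C(C)C)C(C)C | intermediate
19 | aryl 3-methyl-2-(oxomethylidene)but-3-enoate (aryl as in 15; the vinylketene) | C=C(C)C(=C=O)C(=O)Oc1cc(OCc2ccccc2)cc(C)c1OC#CCO[Si](C(C)C)(C(C)C)C(C)C | intermediate (not isolated)
20 | 4-isopropenylcyclobutenone fused at a5–a6 to the seven-membered dioxepinone (racemic at a6) | C=C(C)C12C(=O)C(CO[Si](C(C)C)(C(C)C)C(C)C)=C1Oc1c(C)cc(OCc3ccccc3)cc1OC2=O | intermediate (not isolated)
21 | dienylketene: benzodioxepinone with isopropenyl on a6 and the silyloxymethyl ketene arm on a5 | C=C(C)C1=C(C(CO[Si](C(C)C)(C(C)C)C(C)C)=C=O)Oc2c(C)cc(OCc3ccccc3)cc2OC1=O | intermediate (not isolated)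
22 | cyclohexa-2,4-dienone tautomer of 23 (a2 is CH2, a3 is C=O) | O=C1CC(C)=C2C(=O)Oc3cc(OCc4ccccc4)cc(C)c3OC2=C1CO[Si](C(C)C)(C(C)C)C(C)C | intermediate (not isolated)
23 | 8-(benzyloxy)-3-hydroxy-1,6-dimethyl-4-{[(triisopropylsilyl)oxy]methyl}-11H-dibenzo[b,e][1,4]dioxepin-11-one | Cc1cc(O)c(CO[Si](C(C)C)(C(C)C)C(C)C)c2c1C(=O)Oc1cc(OCc3ccccc3)cc(C)c1O2 | intermediate
24 | 8-(benzyloxy)-3-hydroxy-4-(hydroxymethyl)-1,6-dimethyl-11H-dibenzo[b,e][1,4]dioxepin-11-one | Cc1cc(O)c(CO)c2c1C(=O)Oc1cc(OCc3ccccc3)cc(C)c1O2 | intermediate
25 | 8-(benzyloxy)-3-hydroxy-1,6-dimethyl-11-oxo-11H-dibenzo[b,e][1,4]dioxepine-4-carbaldehyde | Cc1cc(O)c(C=O)c2c1C(=O)Oc1cc(OCc3ccccc3)cc(C)c1O2 | intermediate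
26 | 3,8-dihydroxy-1,6-dimethyl-11-oxo-11H-dibenzo[b,e][1,4]dioxepine-4-carbaldehyde | Cc1cc(O)c(C=O)c2c1C(=O)Oc1cc(O)cc(C)c1O2 | intermediate
27 | 3-methylbut-2-enoic acid | CC(C)=CC(=O)O | starting material
28 | mollicellin A | Cc1cc(O)c(C=O)c2c1C(=O)Oc1cc3c(c(C)c1O2)C(=O)CC(C)(C)O3 | target

## Step count and least certain steps

Total step count: 14. Longest linear sequence: 14 steps (1 to 28).

Step 10 (key step). The ketene may fail to reach the tethered alkyne in time, because the ester has to turn into its E geometry and a medium-sized array has to fold. Ketene dimerisation, capture by moisture or by the phenol of 23 already formed, addition through the ester carbonyl, or photo-Fries cleavage of the aryl ester would then take over. The fallback sets out from 12 and returns at 23, using the untethered, established form of the benzannulation and an ordinary lactonisation.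
- Allyl 2-diazoacetate (catalogue reagent) is added to 16 with DBU to give allyl 2-diazo-3-hydroxy-4-methylpent-4-enoate F1, which is oxidised as in step 9 to allyl 2-diazo-4-methyl-3-oxopent-4-enoate F2.
- F2 and 12 are irradiated together and then heated to give the diaryl ether allyl ester F3, with regiochemistry set by the polarity of the alkynyl ether.
- Pd(PPh3)4 and morpholine free the carboxylic acid F4, and Bu4NF (1 equiv) then frees the b1 phenol to give the hydroxy acid F5.
- Lactonisation with 2,4,6-trichlorobenzoyl chloride/Et3N and DMAP at high dilution closes the seven-membered ring to 23.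

Step 3. Over-alkylation, or alkylation at the hindered hydroxyl, would give a mixture of benzyl ethers. The fallback sets out from 1 and returns at 5, with every oxygen placed by a regiodefined reaction.
- Monobenzylation of 1 gives 3-(benzyloxy)-5-methylphenol F6.
- Ortho-formylation with MgCl2, Et3N and paraformaldehyde, directed para to the benzyloxy group, gives 4-(benzyloxy)-2-hydroxy-6-methylbenzaldehyde F7.
- Allylation gives 2-(allyloxy)-4-(benzyloxy)-6-methylbenzaldehyde F8.
- Baeyer–Villiger oxidation with mCPBA gives 2-(allyloxy)-4-(benzyloxy)-6-methylphenyl formate F9, which is cleaved with K2CO3/MeOH to 5.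

Step 6. The acetylide or residual n-BuLi may attack silicon instead of the chloromethyl carbon, or alkylation may be incomplete. The fallback sets out from 9 (through 11) and returns at 12: 11 is trapped with paraformaldehyde to give the propargylic alcohol 3-{4-(benzyloxy)-2-methyl-6-[(triisopropylsilyl)oxy]phenoxy}prop-2-yn-1-ol F10, which is silylated with iPr3SiCl and imidazole.

Step 7. The second silyl ether may also be lost, or the liberated b1 oxygen may add across the neighbouring alkynyl ether before acyl transfer is complete. The fallback sets out from 12 and returns at 15: the phenoxide is trapped at −78 °C with bromoacetyl bromide, a faster and irreversible acyl donor, to give the aryl bromoacetate F11, and the diazo group is then made with N,N'-ditosylhydrazine and DBU.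

Step 14. Conjugate (alkylative) attack of the acid on ring B, acylation at b2, or condensation of the protonated aldehyde with ring B of a second molecule may compete. The fallback sets out from 26 and returns at 28 in stages.
- 3-Methylbut-2-enoyl chloride and Et3N at −20 °C acylate the b3 hydroxyl (the a3 hydroxyl is hydrogen-bonded to the aldehyde) to give the b3 3-methylbut-2-enoate F12.
- Fries rearrangement with TiCl4 moves the acyl group to b4 to give the ortho-hydroxyaryl enone F13.
- Mild base (NaOAc, EtOH) closes the pyranone by oxa-Michael addition.

## Further compounds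

F1 | step 10 | allyl 2-diazo-3-hydroxy-4-methylpent-4-enoate (racemic) | C=CCOC(=O)C(=[N+]=[N-])C(O)C(C)=C
F2 | step 10 | allyl 2-diazo-4-methyl-3-oxopent-4-enoate | C=CCOC(=O)C(=[N+]=[N-])C(=O)C(C)=C
F3 | step 10 | allyl 2-{4-(benzyloxy)-2-methyl-6-[(triisopropylsilyl)oxy]phenoxy}-4-hydroxy-6-methyl-3-{[(triisopropylsilyl)oxy]methyl}benzoate | C=CCOC(=O)c1c(C)cc(O)c(CO[Si](C(C)C)(C(C)C)C(C)C)c1Oc1c(C)cc(OCc2ccccc2)cc1O[Si](C(C)C)(C(C)C)C(C)C
F4 | step 10 | 2-{4-(benzyloxy)-2-methyl-6-[(triisopropylsilyl)oxy]phenoxy}-4-hydroxy-6-methyl-3-{[(triisopropylsilyl)oxy]methyl}benzoic acid | OC(=O)c1c(C)cc(O)c(CO[Si](C(C)C)(C(C)C)C(C)C)c1Oc1c(C)cc(OCc2ccccc2)cc1O[Si](C(C)C)(C(C)C)C(C)C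
F5 | step 10 | 2-[4-(benzyloxy)-2-hydroxy-6-methylphenoxy]-4-hydroxy-6-methyl-3-{[(triisopropylsilyl)oxy]methyl}benzoic acid | OC(=O)c1c(C)cc(O)c(CO[Si](C(C)C)(C(C)C)C(C)C)c1Oc1c(C)cc(OCc2ccccc2)cc1O
F6 | step 3 | 3-(benzyloxy)-5-methylphenol | Cc1cc(O)cc(OCc2ccccc2)c1
F7 | step 3 | 4-(benzyloxy)-2-hydroxy-6-methylbenzaldehyde | Cc1cc(OCc2ccccc2)cc(O)c1C=O
F8 | step 3 | 2-(allyloxy)-4-(benzyloxy)-6-methylbenzaldehyde | Cc1cc(OCc2ccccc2)cc(OCC=C)c1C=O
F9 | step 3 | 2-(allyloxy)-4-(benzyloxy)-6-methylphenyl formate | Cc1cc(OCc2ccccc2)cc(OCC=C)c1OC=O
F10 | step 6 | 3-{4-(benzyloxy)-2-methyl-6-[(triisopropylsilyl)oxy]phenoxy}prop-2-yn-1-ol | Cc1cc(OCc2ccccc2)cc(O[Si](C(C)C)(C(C)C)C(C)C)c1OC#CCO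
F11 | step 7 | 5-(benzyloxy)-3-methyl-2-{3-[(triisopropylsilyl)oxy]prop-1-ynyloxy}phenyl 2-bromoacetate | Cc1cc(OCc2ccccc2)cc(OC(=O)CBr)c1OC#CCO[Si](C(C)C)(C(C)C)C(C)C
F12 | step 14 | 4-formyl-3-hydroxy-1,6-dimethyl-11-oxo-11H-dibenzo[b,e][1,4]dioxepin-8-yl 3-methylbut-2-enoate | Cc1cc(O)c(C=O)c2c1C(=O)Oc1cc(OC(=O)C=C(C)C)cc(C)c1O2
F13 | step 14 | 3,8-dihydroxy-1,6-dimethyl-7-(3-methylbut-2-enoyl)-11-oxo-11H-dibenzo[b,e][1,4]dioxepine-4-carbaldehyde | Cc1cc(O)c(C=O)c2c1C(=O)Oc1cc(O)c(C(=O)C=C(C)C)c(C)c1O2
A1 | alternative 1 | 6-(2,4-dioxopentyl)-2,2-dimethyl-4H-1,3-dioxin-4-one | CC(=O)CC(=O)CC1=CC(=O)OC(C)(C)O1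
A2 | alternative 1 | 6-bromo-7-hydroxy-2,2,5-trimethylchroman-4-one | Cc1c(Br)c(O)cc2OC(C)(C)CC(=O)c12
A3 | alternative 1 | 6-bromo-2,2,5-trimethyl-4-oxochroman-7-yl 2,4-dihydroxy-6-methylbenzoate | Cc1cc(O)cc(O)c1C(=O)Oc1cc2OC(C)(C)CC(=O)c2c(C)c1Br
A4 | alternative 2 | 4-hydroxy-2-methyl-6-(2-oxopropoxy)benzoic acid | CC(=O)COc1cc(O)cc(C)c1C(=O)O
A5 | alternative 2 | methyl (E)-but-2-enoate | C/C=C/C(=O)OC
A6 | alternative 2 | trans-4-aryloxy-5-methylcyclohexane-1,3-dione, aryl = 2-carboxy-5-hydroxy-3-methylphenyl (racemic, one enantiomer drawn) | Cc1cc(O)cc(O[C@@H]2[C@@H](C)CC(=O)CC2=O)c1C(=O)O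
A7 | alternative 3 | 2-[(7-hydroxy-2,2,5-trimethyl-4-oxochroman-6-yl)oxy]-3-iodo-6-methoxy-4-methylbenzaldehyde | Cc1cc(OC)c(C=O)c(Oc2c(O)cc3OC(C)(C)CC(=O)c3c2C)c1I
A8 | alternative 3 | mollicellin A a3-methyl ether | Cc1cc(OC)c(C=O)c2c1C(=O)Oc1cc3c(c(C)c1O2)C(=O)CC(C)(C)O3
A9 | alternative 3 | carbon monoxide | [C-]#[O+]
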